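## Retrosynthetic overview

1. Last bond: ring A aryl carbon to C1 of the propane chain, by nickel-catalysed denitrogenative coupling of an aldehyde N–H hydrazone (the former carbonyl carbon reacts as a carbanion) with an unprotected bromoresorcinol.
2. Ring B half: a 3-arylpropanal from a 4,5-dibromo-dihydrobenzofuranol, by site-selective Heck arylation of allyl alcohol at C5, then Stille prenylation at C4.
3. The dihydrofuran (the only ring formed) comes from symmetric 4,5-dibromocatechol: O-tert-prenylation, Claisen shift to C3, Shi epoxidation, 5-exo phenoxide opening (sets C2).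
4. Ring A half: resorcinol mono-prenyl ether, Claisen shift (gives the 1,1-dimethylallyl group), bromination.
5. Ring order: both benzene rings are bought; the dihydrofuran is closed in step 3; nothing is closed afterwards.

Assumption: the [C@H] centre of the SMILES is (R) at C2 of the dihydrobenzofuran (O1, C2, C3, C3a, C4–C7, C7a); ring A is the resorcinol ring and ring B the benzofuran benzene ring.

## Route

Step 1
Reactants: 1 dibromocatechol (4,5-dibromobenzene-1,2-diol, 1.5 equiv); 2 tert-butyl 2-methylbut-3-en-2-yl carbonate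
Product: 3 mono-ether 4,5-dibromo-2-[(2-methylbut-3-en-2-yl)oxy]phenol
Conditions: Pd(PPh3)4 (2 mol %), THF, 0 °C → rt
Reagents that add atoms: none
Why: Tsuji–Trost O-allylation in which zerovalent palladium ionises the tertiary carbonate and the phenoxide attacks the more substituted allyl terminus under kinetic control, the symmetry of 1 allowing only one mono-ether.

Step 2
Reactants: 3 mono-ether 4,5-dibromo-2-[(2-methylbut-3-en-2-yl)oxy]phenol
Product: 5 bis-silyl ether 4,5-dibromo-1,2-bis[(tert-butyldimethylsilyl)oxy]-3-(3-methylbut-2-en-1-yl)benzene, via prenylcatechol 4 (not isolated)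
Conditions: PhMe, 110 °C; then TBSCl, imidazole, DMF, rt
Reagents that add atoms: tert-butyldimethylsilyl chloride (TBSCl), CC(C)(C)[Si](C)(C)Cl
Why: Aromatic Claisen rearrangement of the aryl 1,1-dimethylallyl ether puts a linear prenyl group on the only free ortho carbon (C3), and silylation in the same pot masks the air-sensitive catechol for the oxidation that follows.

Step 3
Reactants: 5 bis-silyl ether 4,5-dibromo-1,2-bis[(tert-butyldimethylsilyl)oxy]-3-(3-methylbut-2-en-1-yl)benzene
Product: 7 dibromide (2R)-4,5-dibromo-2-(2-hydroxypropan-2-yl)-2,3-dihydro-1-benzofuran-7-ol, via bis-silyl (S)-epoxide 6 (not isolated)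
Conditions: ent-Shi ketone (L-fructose-derived, 30 mol %), KHSO5, K2CO3, Bu4NHSO4, MeCN–CH2(OMe)2–aq. Na2B4O7 buffer, 0 °C; extract; then Bu4NF, THF, 0 °C → rt
Reagents that add atoms: potassium peroxymonosulfate (KHSO5), [K+].OOS(=O)(=O)[O-]
Why: Shi asymmetric epoxidation with the enantiomeric ketone gives the (S)-epoxide of the trisubstituted alkene, and fluoride then frees the ortho phenoxide, which opens the epoxide 5-exo at the secondary carbon with SN2 inversion to set (R)-C2 and release the tertiary alcohol (about 90% ee expected, raised by recrystallising 7).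

Step 4
Reactants: 7 dibromide (2R)-4,5-dibromo-2-(2-hydroxypropan-2-yl)-2,3-dihydro-1-benzofuran-7-ol; 8 allyl alcohol (prop-2-en-1-ol, 3 equiv)
Product: 9 bromo aldehyde 3-[(2R)-4-bromo-7-hydroxy-2-(2-hydroxypropan-2-yl)-2,3-dihydro-1-benzofuran-5-yl]propanal
Conditions: Pd(OAc)2 (5 mol %), Bu4NCl, NaHCO3, DMF, 90 °C
Reagents that add atoms: none
Why: Jeffery–Heck arylation of allyl alcohol (β-hydride elimination toward the carbinol then tautomerisation gives the aldehyde) takes place at C5–Br, which has one ortho substituent against two for C4–Br and is not para to the phenoxide that deactivates C4–Br toward oxidative addition.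

Step 5
Reactants: 9 bromo aldehyde 3-[(2R)-4-bromo-7-hydroxy-2-(2-hydroxypropan-2-yl)-2,3-dihydro-1-benzofuran-5-yl]propanal; 10 tributyl(3-methylbut-2-en-1-yl)stannane
Product: 11 prenyl aldehyde 3-[(2R)-7-hydroxy-2-(2-hydroxypropan-2-yl)-4-(3-methylbut-2-en-1-yl)-2,3-dihydro-1-benzofuran-5-yl]propanal
Conditions: Pd(P(t-Bu)3)2 (5 mol %), CsF, dioxane, 80 °C
Reagents that add atoms: none
Why: Stille coupling with a bulky electron-rich phosphine engages the remaining di-ortho-substituted bromide, and reductive elimination from the prenylpalladium intermediate at its unhindered CH2 terminus gives the linear prenyl group.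

Step 6
Reactants: 12 resorcinol (benzene-1,3-diol, 3 equiv); 13 prenyl bromide (1-bromo-3-methylbut-2-ene)
Product: 14 mono-prenyl ether 3-[(3-methylbut-2-en-1-yl)oxy]phenol
Conditions: K2CO3, acetone, reflux
Reagents that add atoms: none
Why: Williamson etherification in which the threefold excess of cheap resorcinol makes the mono-ether the main product.

Step 7
Reactants: 14 mono-prenyl ether 3-[(3-methylbut-2-en-1-yl)oxy]phenol
Product: 15 alkylresorcinol 4-(2-methylbut-3-en-2-yl)benzene-1,3-diol
Conditions: PhNEt2, 190 °C, Ar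
Reagents that add atoms: none
Why: Aromatic Claisen rearrangement turns the prenyl ether into a 1,1-dimethylallyl group on the ortho carbon para to the free hydroxyl, the other ortho carbon (between the two oxygens) being too hindered for the new quaternary centre.

Step 8
Reactants: 15 alkylresorcinol 4-(2-methylbut-3-en-2-yl)benzene-1,3-diol
Product: 16 bromoresorcinol 4-bromo-6-(2-methylbut-3-en-2-yl)benzene-1,3-diol
Conditions: NBS (1.0 equiv), MeCN, −20 °C
Reagents that add atoms: N-bromosuccinimide (NBS), BrN1C(=O)CCC1=O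
Why: Electrophilic aromatic bromination of the resorcinol is far faster than attack on the monosubstituted alkene and goes to C6, which is ortho and para to the two hydroxyls and unhindered.

Step 9
Reactants: 11 prenyl aldehyde 3-[(2R)-7-hydroxy-2-(2-hydroxypropan-2-yl)-4-(3-methylbut-2-en-1-yl)-2,3-dihydro-1-benzofuran-5-yl]propanal; 16 bromoresorcinol 4-bromo-6-(2-methylbut-3-en-2-yl)benzene-1,3-diol; 17 hydrazine monohydrate
Product: 19 target 4-{3-[(2R)-7-hydroxy-2-(2-hydroxypropan-2-yl)-4-(3-methylbut-2-en-1-yl)-2,3-dihydro-1-benzofuran-5-yl]propyl}-6-(2-methylbut-3-en-2-yl)benzene-1,3-diol, via N–H hydrazone 18 (not isolated)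
Conditions: 11, N2H4·H2O (1.2 equiv), THF, rt, then 4 Å sieves; then 16, Ni(cod)2 (10 mol %), PMe3 (20 mol %), DBU (6 equiv), THF, 70 °C
Reagents that add atoms: none
Why: Proposed new method: the closest known reaction type is the nickel-catalysed denitrogenative cross-coupling of N-unsubstituted aldehyde hydrazones with aryl halides (Wolff–Kishner-type carbonyl umpolung), extended here to an aliphatic hydrazone and to free phenols carried as DBU phenoxides; zerovalent nickel adds oxidatively to the C–Br bond of 16, hydrazone 18 binds through nitrogen and is deprotonated, tautomerises to the C-bound diazenyl complex, loses N2 with base, and C(sp2)–C(sp3) reductive elimination joins the former carbonyl carbon to the arene as a CH2 group, leaving the stereocentre and the alkenes untouched.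

## Compound list

1 | 4,5-dibromobenzene-1,2-diol | Oc1cc(Br)c(Br)cc1O | starting material
2 | tert-butyl 2-methylbut-3-en-2-yl carbonate | C=CC(C)(C)OC(=O)OC(C)(C)C | starting material
3 | 4,5-dibromo-2-[(2-methylbut-3-en-2-yl)oxy]phenol | C=CC(C)(C)Oc1cc(Br)c(Br)cc1O | intermediate
4 | 4,5-dibromo-3-(3-methylbut-2-en-1-yl)benzene-1,2-diol | CC(C)=CCc1c(O)c(O)cc(Br)c1Br | intermediate (not isolated)
5 | 4,5-dibromo-1,2-bis[(tert-butyldimethylsilyl)oxy]-3-(3-methylbut-2-en-1-yl)benzene | CC(C)=CCc1c(O[Si](C)(C)C(C)(C)C)c(O[Si](C)(C)C(C)(C)C)cc(Br)c1Br | intermediate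
6 | (3S)-3-({2,3-dibromo-5,6-bis[(tert-butyldimethylsilyl)oxy]phenyl}methyl)-2,2-dimethyloxirane | CC1(C)O[C@H]1Cc2c(O[Si](C)(C)C(C)(C)C)c(O[Si](C)(C)C(C)(C)C)cc(Br)c2Br | intermediate (not isolated)
7 | (2R)-4,5-dibromo-2-(2-hydroxypropan-2-yl)-2,3-dihydro-1-benzofuran-7-ol | Brc1cc(O)c2c(c1Br)C[C@H](C(C)(C)O)O2 | intermediate
8 | prop-2-en-1-ol (allyl alcohol) | C=CCO | starting material
9 | 3-[(2R)-4-bromo-7-hydroxy-2-(2-hydroxypropan-2-yl)-2,3-dihydro-1-benzofuran-5-yl]propanal | O=CCCc1cc(O)c2c(c1Br)C[C@H](C(C)(C)O)O2 | intermediate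
10 | tributyl(3-methylbut-2-en-1-yl)stannane | CCCC[Sn](CCCC)(CCCC)CC=C(C)C | starting material
11 | 3-[(2R)-7-hydroxy-2-(2-hydroxypropan-2-yl)-4-(3-methylbut-2-en-1-yl)-2,3-dihydro-1-benzofuran-5-yl]propanal | O=CCCc1cc(O)c2c(c1CC=C(C)C)C[C@H](C(C)(C)O)O2 | intermediate
12 | benzene-1,3-diol (resorcinol) | Oc1cccc(O)c1 | starting material
13 | 1-bromo-3-methylbut-2-ene (prenyl bromide) | CC(C)=CCBr | starting material
14 | 3-[(3-methylbut-2-en-1-yl)oxy]phenol | CC(C)=CCOc1cccc(O)c1 | intermediate
15 | 4-(2-methylbut-3-en-2-yl)benzene-1,3-diol | C=CC(C)(C)c1ccc(O)cc1O | intermediate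
16 | 4-bromo-6-(2-methylbut-3-en-2-yl)benzene-1,3-diol | C=CC(C)(C)c1cc(Br)c(O)cc1O | intermediate
17 | hydrazine monohydrate | NN.O | starting material
18 | (2R)-5-(3-hydrazinylidenepropyl)-2-(2-hydroxypropan-2-yl)-4-(3-methylbut-2-en-1-yl)-2,3-dihydro-1-benzofuran-7-ol | NN=CCCc1cc(O)c2c(c1CC=C(C)C)C[C@H](C(C)(C)O)O2 | intermediate (not isolated)
19 | 4-{3-[(2R)-7-hydroxy-2-(2-hydroxypropan-2-yl)-4-(3-methylbut-2-en-1-yl)-2,3-dihydro-1-benzofuran-5-yl]propyl}-6-(2-methylbut-3-en-2-yl)benzene-1,3-diol | C=CC(C)(C)c1cc(CCCc2cc(O)c3c(c2CC=C(C)C)C[C@H](C(C)(C)O)O3)c(O)cc1O | target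

## Step count and risks

Total steps: 9. Longest linear sequence: 6 (steps 1, 2, 3, 4, 5, 9); ring A is made in 3 steps (6–8) and joined in step 9.

The three steps most likely to fail:

Step 9. The hydrazone is aliphatic, so the alkylnickel intermediate has β-hydrogens, and the coupling must run with three free phenols and a very electron-rich aryl bromide. Fallback: set out from aldehyde 11 and reduce it (NaBH4, MeOH, 0 °C) to the primary alcohol (2R)-5-(3-hydroxypropyl)-2-(2-hydroxypropan-2-yl)-4-(3-methylbut-2-en-1-yl)-2,3-dihydro-1-benzofuran-7-ol F1. Convert this with CBr4 and PPh3 (CH2Cl2, 0 °C) into the primary bromide (2R)-5-(3-bromopropyl)-2-(2-hydroxypropan-2-yl)-4-(3-methylbut-2-en-1-yl)-2,3-dihydro-1-benzofuran-7-ol F2. Join F2 to bromide 16 by nickel-catalysed reductive cross-electrophile coupling (NiI2, 4,4'-di-tert-butyl-2,2'-bipyridine, Zn, NaI, DMA, 60 °C), a method that tolerates protic groups; this comes back to the route at 19.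

Step 4. Discrimination between the two C–Br bonds may be incomplete at 90 °C, and the free aldehyde can give branched isomers or aldol products under the basic conditions. Fallback: set out from dibromide 7 and replace the Heck reaction by a Negishi coupling at rt–40 °C with the masked homoenolate reagent [2-(1,3-dioxolan-2-yl)ethyl]zinc bromide (3.5 equiv, Pd(OAc)2, SPhos, THF). The lower temperature sharpens the steric and electronic preference for C5 and gives the acetal (2R)-4-bromo-5-[2-(1,3-dioxolan-2-yl)ethyl]-2-(2-hydroxypropan-2-yl)-2,3-dihydro-1-benzofuran-7-ol F3. Mild hydrolysis (1 M HCl, THF, rt) comes back to the route at 9. This answers the reactivity and aldehyde problems; the site preference still rests on the same steric and electronic bias.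

Step 5. The bromide is flanked on both sides and para to a phenoxide, the enolisable aldehyde is exposed to CsF at 80 °C, and some branched (reverse-prenyl) product could form. Fallback: set out from bromo aldehyde 9 and couple it with the smaller allyltributylstannane (Pd(P(t-Bu)3)2, CsF, dioxane, 50 °C), where no regiochemical question arises, to give 3-[(2R)-7-hydroxy-2-(2-hydroxypropan-2-yl)-4-(prop-2-en-1-yl)-2,3-dihydro-1-benzofuran-5-yl]propanal F4. Cross-metathesis of F4 with excess 2-methylbut-2-ene (second-generation Grubbs catalyst, RuCl2(=CHPh)(H2IMes)(PCy3), CH2Cl2, 40 °C) builds the prenyl group and comes back to the route at 11.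

Further compounds
F1 | step 9 | (2R)-5-(3-hydroxypropyl)-2-(2-hydroxypropan-2-yl)-4-(3-methylbut-2-en-1-yl)-2,3-dihydro-1-benzofuran-7-ol | OCCCc1cc(O)c2c(c1CC=C(C)C)C[C@H](C(C)(C)O)O2
F2 | step 9 | (2R)-5-(3-bromopropyl)-2-(2-hydroxypropan-2-yl)-4-(3-methylbut-2-en-1-yl)-2,3-dihydro-1-benzofuran-7-ol | BrCCCc1cc(O)c2c(c1CC=C(C)C)C[C@H](C(C)(C)O)O2
F3 | step 4 | (2R)-4-bromo-5-[2-(1,3-dioxolan-2-yl)ethyl]-2-(2-hydroxypropan-2-yl)-2,3-dihydro-1-benzofuran-7-ol | C1COC(CCc2cc(O)c3c(c2Br)C[C@H](C(C)(C)O)O3)O1
F4 | step 5 | 3-[(2R)-7-hydroxy-2-(2-hydroxypropan-2-yl)-4-(prop-2-en-1-yl)-2,3-dihydro-1-benzofuran-5-yl]propanal | O=CCCc1cc(O)c2c(c1CC=C)C[C@H](C(C)(C)O)O2
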